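## The problem

1. Ligraminol C (10) is an open-chain 8-O-4′ neolignan. Veratryl ring A (C1–C6, OMe at C3 and C4) carries the chain C7H(OAc)–C8H(OAr)–C9H3. O4′ of ring B (C1′–C6′, OMe at C3′) is the ether oxygen on C8, and C1′, para to O4′, bears a (Z)-propenyl group (C7′=C8′–C9′).
2. CIP analysis of the given SMILES gives 7R,8R, which is the threo series, and Z at C7′=C8′.
3. No ring holds C7 and C8, and they are the only stereocentres, so their relative and absolute configuration must come from acyclic 1,2-induction or from a catalyst.
4. The two oxygens differ (ester on C7, aryl ether on C8). A route through a 7,8-diol must therefore tell two secondary hydroxyls apart, and an SN2 construction of the hindered C8–O4′ bond on a stereodefined carbon must contend with elimination, participation by O7 and the counting of inversions.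
5. Two groups are fragile. The C7 acetate is a benzylic ester para to the C4 methoxy donor and ionises (epimerises) under protic or Lewis acid. The Z-styrene is the less stable geometric isomer and drifts to E with acid, radicals, unsaturated metal hydrides or light.
6. The enabling feature is the C8–H bond, which lies between C7 and O4′. Once C7 is a carbonyl conjugated with ring A, this hydrogen is acidified by the aroyl group and by the aryloxy oxygen, so C8 is stereolabile at the ketone level and frozen at the alcohol level.
7. In the same ketone, ring A sits directly on the prochiral C7=O, the arrangement that arene–Ru/monosulfonyldiamine hydride-transfer catalysts read best.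
8. Both stereocentres can therefore be set in one reduction of material that carries no stereochemical information.

## Retrosynthesis

**10 ⇒ 9.** The cut is the O7–acyl bond. The benzylic acetate is the most easily ionised group of the target, so it is removed first in the analysis and installed last in the synthesis. Cutting O7–C(acyl) rather than C7–O7 leaves the stereocentre untouched. The forward reaction must be a non-ionising, basic O-acylation that leaves the Z-olefin alone.

**9 ⇒ 7 + 8.** The cut is the sp2–sp2 bond C1′–C7′. The neighbouring cut, C7′=C8′ (olefination of an aryl aldehyde), would create the geometry in the flask and leave it to kinetic selectivity. The C1′–C7′ cut takes the geometry ready-made from 8 and only asks for retention. The bromine of 7 is a placeholder, inert to base and to hydride transfer, so the labile olefin enters after all such steps. As a heavy atom in a likely crystalline alcohol, it should also allow stereochemical upgrading and an independent check of absolute configuration. The forward reaction is a stereoretentive cross-coupling on an electron-rich aryl bromide that bears a free alcohol.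

**7 ⇒ 4 (through 5 and 6), the key disconnection.** The cut is the C7–H bond, and with it the configurations of both C7 and C8 are erased.

- The neighbouring cuts all demand that one centre be made first and then control the other in an open chain. These are C8–O4′ on a stereodefined carbon, C7–C1 by aryl addition to an α-aryloxy aldehyde, and C7–C8.
- At the ketone level the distinction O7/O8 is built in by oxidation state. C8 equilibrates through the achiral enol 5, and a chiral hydride-transfer catalyst can draw only the matched enantiomer 6 out of the racemate.
- The precursor 4 has no defined stereoelement, whereas 7 has both.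
- The forward reaction needs racemisation faster than reduction of the mismatched enantiomer, irreversible hydride delivery, catalyst control at C7, and a non-chelated (threo-selective) discrimination at C8.

**4 ⇒ 2 + 3.** The cut is C8–O4′, the same bond that is troublesome on a stereodefined carbon. Here it is made on a racemic, carbonyl-activated secondary bromide, where configuration is irrelevant and SN2 is accelerated. The skeleton falls into an achiral phenol 3 and a racemic bromide 2. The forward reaction only has to favour substitution over dehydrobromination.

**2 ⇒ 1.** The cut is C8–Br. The ketone that will later make C8 labile also directs the halogen to C8 through its enol. The forward reaction must brominate the α-carbon and not the activated ring A.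

## Roads not taken

**Alternative 1:** This is the most obvious route. It cuts C8–O4′ on a stereodefined carbon.

- Sharpless asymmetric dihydroxylation of (E)-methyl isoeugenol A1 would give the threo (7S,8S)-diol A2. After masking of O7, Mitsunobu displacement at C8 by (Z)-isoeugenol A3 would give the ether A4.
- syn-Dihydroxylation of an E-olefin followed by one inversion ends in the erythro series (7S,8R). The threo target then needs one of two things. One is the Z-olefin, a poor substrate class for this dihydroxylation. The other is a second inversion at C7, a p-alkoxybenzylic carbon that reacts by ionisation rather than by clean SN2.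
- The route also pays for telling O7 from O8 (protection and deprotection). It risks O7 participation and elimination in the Mitsunobu step, and it must prepare A3 and carry its olefin throughout.
- In the chosen plan O7 and O8 are never alike, C8–O4′ is formed where configuration does not matter, and no inversion has to be counted.

**Alternative 2:** This cuts C8–O4′ and C7–O together, as in the presumed biosynthesis.

- One-electron oxidation of (E)-isoeugenol A5 in the presence of A3 would join C8 of one phenoxyl radical to O4′ of the other and give the quinone methide A6. Acetate capture at C7 and O-methylation at O4 would finish a very short route.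
- Both guaiacyl monomers have a free C5/C5′ position, so 8–5′ and 8–8′ coupling compete with 8–O–4′.
- Both phenols are oxidised at similar potential, so homo- and cross-coupling are statistical, and A3 can lose its geometry in its own delocalised radical.
- Nothing in the radical pair fixes the absolute configuration at C8, and addition to the planar A6 is only weakly face-selective. All stereoisomers would have to be separated and resolved at the end.
- The chosen plan keeps the simplicity of a two-monomer union but adds a step that converts the whole mixture into one isomer.

**Alternative 3:** This cuts O4′–C4′, the aryl–oxygen bond, so that C8 keeps its configuration.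

- The (7R,8R)-diol A7 already has the threo relation. SNAr of its C8 alkoxide on 4-fluoro-3-methoxybenzaldehyde A8 would give the aldehyde A9, and a Z-selective Wittig ethylidenation and acetylation would finish.
- This is short and free of inversions, but the two secondary alkoxides of A7 are nearly equal in nucleophilicity.
- The formyl group that permits the SNAr also permits O8→O7 aryl migration through a five-membered spiro Meisenheimer adduct (Smiles). The regiochemistry would therefore be under thermodynamic control.
- A non-stabilised ylide on an electron-rich aryl aldehyde leaves the olefin geometry to kinetic selectivity at the last C–C bond formation.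
- In the chosen plan the regiochemistry follows from the oxidation level and the geometry comes with 8.

Key step: step 3

Assumption: neolignan numbering is used throughout (ring A C1–C6, chain C7–C9, ring B C1′–C6′, propenyl C7′–C9′), and compounds 1, 3 and 8 are taken as commercially available.

## Steps

Step 1
Reactants: 1 1-(3,4-dimethoxyphenyl)propan-1-one
Product: 2 rac-2-bromo-1-(3,4-dimethoxyphenyl)propan-1-one
Conditions: CuBr2 (2.1 equiv), EtOAc/CHCl3 1:1, reflux
Reagents that add atoms: copper(II) bromide, [Cu+2].[Br-].[Br-]
Why: α-Bromination of an aryl ketone through its enol with CuBr2 (King–Ostrum conditions); the mild heterogeneous bromine source should spare the activated ring A that free bromine would attack, and C8 is formed racemic, which the plan allows.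

Step 2
Reactants: 2 rac-2-bromo-1-(3,4-dimethoxyphenyl)propan-1-one; 3 4-bromo-2-methoxyphenol
Product: 4 rac-2-(4-bromo-2-methoxyphenoxy)-1-(3,4-dimethoxyphenyl)propan-1-one
Conditions: K2CO3 (1.5 equiv), acetone, reflux
Reagents that add atoms: none
Why: Williamson-type SN2 of a phenoxide on an α-bromo ketone, the classical entry to 8-O-4′ keto ethers; the adjacent carbonyl accelerates displacement over elimination, and no stereochemical demand is made because C8 is racemised on purpose in step 3.

Step 3
Reactants: 4 rac-2-(4-bromo-2-methoxyphenoxy)-1-(3,4-dimethoxyphenyl)propan-1-one
Product: 7 (1R,2R)-2-(4-bromo-2-methoxyphenoxy)-1-(3,4-dimethoxyphenyl)propan-1-ol, via achiral enol 5 (not isolated), via (R)-ketone 6 (not isolated)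
Conditions: RuCl[(S,S)-TsDPEN](p-cymene) (1 mol %), DBU (3 equiv), HCO2H (2.5 equiv, slow addition), MeCN, 40 °C, Ar
Reagents that add atoms: none
Why: This is a dynamic kinetic resolution by Noyori–Ikariya asymmetric transfer hydrogenation: free DBU removes the C8–H of 4, acidified by the veratroyl C7=O and by O4′, so that the two ketone enantiomers interconvert through the achiral enol(ate) 5, while the 18-electron Ru–H/N–H species fed by formate passes hydride to C7 and a proton to O7 in a six-membered outer-sphere transition state. The closest known reactions are the transfer-hydrogenative DKR of benzoins to threo-hydrobenzoins and of α-alkoxy-β-keto esters to syn-diol monoethers, and the base-driven hydrogenative DKR of 2-alkoxycycloalkanones with related Ru–H/N–H catalysts. C7 is set by the catalyst: the CH/π contact between the η6-cymene and ring A orients the aryl ketone as it orients acetophenone, so the (S,S)-ligand should deliver hydride to the Si face and give 7R, the same spatial sense as (S)-1-phenylethanol and (R,R)-hydrobenzoin (the descriptor differs only because C8 outranks C1). C8 is set by selection between the equilibrating enantiomers: on that face only the (R)-ketone 6 can take up the polar Felkin–Anh arrangement, with C8–O4′ anti to the incoming hydride, C9H3 beside the carbonyl oxygen and C8–H on the hydride path next to ring A, and this arrangement leads to the threo (7R,8R) alcohol. The catalyst offers no Lewis-acidic site, so the O7/O4′ chelate pathway that leads metal borohydrides towards the erythro alcohol is closed. The step needs racemisation to outrun reduction of the mismatched (S)-ketone and the reduction to be irreversible; the electron-rich veratroyl carbonyl takes up hydride slowly, formic acid is dosed slowly, loss of CO2 forbids the back reaction, and 7 has no acidic C8–H, so both centres are frozen once formed. No ring is closed, and the aryl bromide and the aryl ethers should survive because the saturated Ru–H has no free site for oxidative addition.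

Step 4
Reactants: 7 (1R,2R)-2-(4-bromo-2-methoxyphenoxy)-1-(3,4-dimethoxyphenyl)propan-1-ol; 8 (Z)-prop-1-en-1-ylboronic acid
Product: 9 (1R,2R)-1-(3,4-dimethoxyphenyl)-2-{2-methoxy-4-[(Z)-prop-1-en-1-yl]phenoxy}propan-1-ol
Conditions: 8 (1.5 equiv), Pd(dppf)Cl2·CH2Cl2 (3 mol %), K2CO3 (2 equiv), dioxane/H2O 5:1, 70 °C, degassed, dark
Reagents that add atoms: none
Why: Suzuki–Miyaura coupling; transmetalation and reductive elimination of alkenylboron reagents proceed with retention of olefin geometry, so the Z configuration comes with 8. The free alcohol and the ethers are tolerated, and C7 and C8 no longer carry an acidic hydrogen, so the carbonate base cannot touch them.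

Step 5
Reactants: 9 (1R,2R)-1-(3,4-dimethoxyphenyl)-2-{2-methoxy-4-[(Z)-prop-1-en-1-yl]phenoxy}propan-1-ol
Product: 10 ligraminol C, (1R,2R)-1-(3,4-dimethoxyphenyl)-2-{2-methoxy-4-[(Z)-prop-1-en-1-yl]phenoxy}propyl acetate
Conditions: Ac2O (2 equiv), pyridine (4 equiv), DMAP (5 mol %), CH2Cl2, 0 °C to rt, dark; NaHCO3 work-up, Et3N-deactivated silica
Reagents that add atoms: acetic anhydride, CC(=O)OC(C)=O
Why: DMAP-catalysed O-acylation; the C7–O7 bond is not broken, so 7R is retained, and the basic, non-ionising medium should protect both the benzylic centre and the Z-styrene.

## Compound list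

1 | 1-(3,4-dimethoxyphenyl)propan-1-one | CCC(=O)c1ccc(OC)c(OC)c1 | starting material
2 | rac-2-bromo-1-(3,4-dimethoxyphenyl)propan-1-one | CC(Br)C(=O)c1ccc(OC)c(OC)c1 | intermediate
3 | 4-bromo-2-methoxyphenol | COc1cc(Br)ccc1O | starting material
4 | rac-2-(4-bromo-2-methoxyphenoxy)-1-(3,4-dimethoxyphenyl)propan-1-one | COc1cc(Br)ccc1OC(C)C(=O)c1ccc(OC)c(OC)c1 | intermediate
5 | 2-(4-bromo-2-methoxyphenoxy)-1-(3,4-dimethoxyphenyl)prop-1-en-1-ol, achiral enol (present as its enolate; either geometry serves) | COc1cc(Br)ccc1OC(C)=C(O)c1ccc(OC)c(OC)c1 | intermediate
6 | (2R)-2-(4-bromo-2-methoxyphenoxy)-1-(3,4-dimethoxyphenyl)propan-1-one | COc1cc(Br)ccc1O[C@H](C)C(=O)c1ccc(OC)c(OC)c1 | intermediate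
7 | (1R,2R)-2-(4-bromo-2-methoxyphenoxy)-1-(3,4-dimethoxyphenyl)propan-1-ol | COc1cc(Br)ccc1O[C@H](C)[C@H](O)c1ccc(OC)c(OC)c1 | intermediate
8 | (Z)-prop-1-en-1-ylboronic acid | C/C=C\B(O)O | starting material
9 | (1R,2R)-1-(3,4-dimethoxyphenyl)-2-{2-methoxy-4-[(Z)-prop-1-en-1-yl]phenoxy}propan-1-ol | C/C=C\c1ccc(O[C@H](C)[C@H](O)c2ccc(OC)c(OC)c2)c(OC)c1 | intermediate
10 | ligraminol C, (1R,2R)-1-(3,4-dimethoxyphenyl)-2-{2-methoxy-4-[(Z)-prop-1-en-1-yl]phenoxy}propyl acetate | C/C=C\c1ccc(O[C@H](C)[C@H](OC(C)=O)c2ccc(OC)c(OC)c2)c(OC)c1 | target

## Step count and least certain steps

Total step count: 5. Longest linear sequence: 5 (1 → 2 → 4 → 7 → 9 → 10).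

**Step 3 (key step).**
- The most likely failure is that enolisation of 4 is too slow relative to hydride transfer. Compound 4 lacks the second acidifying group of the best-known substrates. The reaction would then degenerate into a kinetic resolution that stalls near half conversion or drags the mismatched enantiomer through.
- The second risk is weak discrimination between the C8 epimers, because an aryl ether oxygen is a weaker polar director than the oxygen functions of the precedents.
- Fallback: C8 is taken from the chiral pool instead of being funnelled.
  - Setting out from 3, a Mitsunobu reaction with ethyl (S)-lactate (inversion) would give ethyl (2R)-2-(4-bromo-2-methoxyphenoxy)propanoate F1.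
  - Aminolysis with N,O-dimethylhydroxylamine hydrochloride/iPrMgCl would give the Weinreb amide (2R)-2-(4-bromo-2-methoxyphenoxy)-N-methoxy-N-methylpropanamide F2.
  - Commercial 3,4-dimethoxyphenylmagnesium bromide at low temperature would give the enantiopure ketone 6, where the route is rejoined.
  - Compound 6 is then reduced with the same (S,S)-catalyst in the acidic, non-epimerising formic acid/triethylamine azeotrope, where catalyst control at C7 alone decides the outcome, to give 7.

**Step 4.**
- An electron-rich aryl bromide needs heat for oxidative addition. Under these conditions partial Z→E erosion by reversible Pd–H addition/elimination and protodeboronation of 8 are the likely losses.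
- Fallback: the geometry is created by syn-addition of hydrogen instead of being transferred.
  - Setting out from 7, Sonogashira coupling with propyne (PdCl2(PPh3)2, CuI, Et3N, sealed vessel) would give (1R,2R)-1-(3,4-dimethoxyphenyl)-2-[2-methoxy-4-(prop-1-yn-1-yl)phenoxy]propan-1-ol F3.
  - Lindlar semihydrogenation (Pd/CaCO3/Pb, quinoline, H2, 1 atm) would return to the route at 9.

**Step 5.**
- The hindered C7–OH, hydrogen-bonded to the neighbouring ether oxygens, may acylate sluggishly. Forcing conditions or a prolonged reaction would invite Z→E drift and incipient ionisation at C7.
- Fallback: the ester is installed before the olefin exists.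
  - Setting out from 7, acetylation (which may be forced on this robust bromide) would give (1R,2R)-2-(4-bromo-2-methoxyphenoxy)-1-(3,4-dimethoxyphenyl)propyl acetate F4.
  - An anhydrous, fluoride-promoted Suzuki–Miyaura coupling with 8 (CsF, THF, Pd/SPhos) would then spare the ester and arrive directly at 10.

**Step 1.**
- Electrophilic bromination of the activated ring A (C6) and α,α-dibromination may compete with the desired monobromination.
- Fallback: the site is fixed by a preformed enol derivative.
  - Setting out from 1, TMSOTf/Et3N would give (Z)-[1-(3,4-dimethoxyphenyl)prop-1-en-1-yl]oxy(trimethyl)silane F5.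
  - The C8 of F5 is far more nucleophilic than ring A, and NBS in THF at −78 °C would return to the route at 2.

## Further compounds

F1 | step 3 | ethyl (2R)-2-(4-bromo-2-methoxyphenoxy)propanoate | COc1cc(Br)ccc1O[C@H](C)C(=O)OCC
F2 | step 3 | (2R)-2-(4-bromo-2-methoxyphenoxy)-N-methoxy-N-methylpropanamide | COc1cc(Br)ccc1O[C@H](C)C(=O)N(C)OC
F3 | step 4 | (1R,2R)-1-(3,4-dimethoxyphenyl)-2-[2-methoxy-4-(prop-1-yn-1-yl)phenoxy]propan-1-ol | CC#Cc1ccc(O[C@H](C)[C@H](O)c2ccc(OC)c(OC)c2)c(OC)c1
F4 | step 5 | (1R,2R)-2-(4-bromo-2-methoxyphenoxy)-1-(3,4-dimethoxyphenyl)propyl acetate | COc1cc(Br)ccc1O[C@H](C)[C@H](OC(C)=O)c1ccc(OC)c(OC)c1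
F5 | step 1 | (Z)-[1-(3,4-dimethoxyphenyl)prop-1-en-1-yl]oxy(trimethyl)silane | C/C=C(\O[Si](C)(C)C)c1ccc(OC)c(OC)c1
A1 | alternative 1 | (E)-methyl isoeugenol, 1,2-dimethoxy-4-[(E)-prop-1-en-1-yl]benzene | C/C=C/c1ccc(OC)c(OC)c1
A2 | alternative 1 | (1S,2S)-1-(3,4-dimethoxyphenyl)propane-1,2-diol | O[C@@H](C)[C@@H](O)c1ccc(OC)c(OC)c1
A3 | alternative 1 | (Z)-isoeugenol, 2-methoxy-4-[(Z)-prop-1-en-1-yl]phenol | C/C=C\c1ccc(O)c(OC)c1
A4 | alternative 1 | (1S,2R)-1-(3,4-dimethoxyphenyl)-2-{2-methoxy-4-[(Z)-prop-1-en-1-yl]phenoxy}propan-1-ol (erythro) | C/C=C\c1ccc(O[C@H](C)[C@@H](O)c2ccc(OC)c(OC)c2)c(OC)c1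
A5 | alternative 2 | (E)-isoeugenol, 2-methoxy-4-[(E)-prop-1-en-1-yl]phenol | C/C=C/c1ccc(O)c(OC)c1
A6 | alternative 2 | rac-2-methoxy-4-(2-{2-methoxy-4-[(Z)-prop-1-en-1-yl]phenoxy}propylidene)cyclohexa-2,5-dien-1-one (quinone methide) | C/C=C\c1ccc(OC(C)C=C2C=CC(=O)C(OC)=C2)c(OC)c1
A7 | alternative 3 | (1R,2R)-1-(3,4-dimethoxyphenyl)propane-1,2-diol | O[C@H](C)[C@H](O)c1ccc(OC)c(OC)c1
A8 | alternative 3 | 4-fluoro-3-methoxybenzaldehyde | COc1cc(C=O)ccc1F
A9 | alternative 3 | 4-{[(1R,2R)-1-(3,4-dimethoxyphenyl)-1-hydroxypropan-2-yl]oxy}-3-methoxybenzaldehyde | O=Cc1ccc(O[C@H](C)[C@H](O)c2ccc(OC)c(OC)c2)c(OC)c1
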